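**Plan**

Retrosynthesis: the phenol is traced to its aryl methyl ether (O–CH3 cut). The benzene ring is then cut at C3–C4 and C5–C6 (chain carbon = C1, oxygen-bearing carbon = C4), which leads to a 5-alkyl-2-pyrone and a ketene acetal, with CO2 and methanol lost on the way to the arene.
The pyrone C5–CH2 bond is cut next (sp2–sp3 cross-coupling) and the acyl C–O bond of the ester last.
Forward: docosanoic acid (1) and allyl alcohol (2) give allyl ester 3; 5-bromo-2H-pyran-2-one (4) is coupled with the 9-BBN adduct 5 of 3, which joins the whole ester chain to the heterocycle (pyrone 6).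
The only carbocycle then arises when 6 and 1,1-dimethoxyethene (7) pass through adducts 8 and 9 to anisole 10; O-demethylation gives the target 11.
The target has no stereocentre and no stereogenic double bond, so no step has to set configuration.

Key step: step 3

Remark: 5-bromo-2H-pyran-2-one and 1,1-dimethoxyethene are taken as purchasable.

**Step 1**
Reactants: 1 docosanoic acid, 2 prop-2-en-1-ol (allyl alcohol)
Product: 3 prop-2-en-1-yl docosanoate (allyl docosanoate)
Conditions: 2 (5 equiv), TsOH·H2O (5 mol%), toluene, reflux, Dean–Stark
Reagents that add atoms: none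
Why: Fischer esterification, driven to completion by excess alcohol and azeotropic removal of water; the terminal alkene is inert to catalytic sulfonic acid.

**Step 2**
Reactants: 3 prop-2-en-1-yl docosanoate, 4 5-bromo-2H-pyran-2-one
Product: 6 3-(6-oxo-6H-pyran-3-yl)propyl docosanoate, via alkylborane 5 (not isolated)
Conditions: 9-BBN (0.5 M in THF, 1.3 equiv), 3 (1.3 equiv), THF, 0 °C → rt; then 4 (1.0 equiv), PdCl2(dppf)·CH2Cl2 (5 mol%), K3PO4 (3 M aq, 3 equiv), DMF, rt → 45 °C
Reagents that add atoms: none
Why: Anti-Markovnikov hydroboration with 9-BBN puts boron on the terminal carbon without touching the ester, and B-alkyl Suzuki–Miyaura coupling (oxidative addition of the pyrone C–Br bond to zerovalent palladium, phosphate-assisted transmetalation, reductive elimination from the wide-bite-angle dppf complex ahead of β-hydride elimination) then attaches the primary alkyl group to C5 of the pyrone under base mild enough for the lactone.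

**Step 3**
Reactants: 6 3-(6-oxo-6H-pyran-3-yl)propyl docosanoate, 7 1,1-dimethoxyethene
Product: 10 3-(4-methoxyphenyl)propyl docosanoate, via bridged lactone 8 (not isolated), via ketal diene 9 (not isolated)
Conditions: 7 (10 equiv), iPr2NEt (10 mol%), toluene, sealed tube, 150 °C; then PPTS (cat.), CH2Cl2, rt
Reagents that add atoms: none
Why: The pyrone serves as the electron-poor 4π unit (C3 to C6) and the ketene acetal as the electron-rich 2π unit in an inverse-electron-demand Diels–Alder reaction giving bridged lactone 8; retro-[4+2] loss of CO2 gives diene 9, and 1,2-elimination of methanol across the ketal carbon and its CH2 neighbour (thermal, completed by a trace of PPTS through an O-methylated arenium ion) gives the anisole. The closest known reaction type is the aromatising cycloaddition of coumalate esters and halo-2-pyrones with ketene acetals; the 5-alkyl pyrone lacks their acceptor group, hence the large excess of 7, the sealed vessel at 150 °C and the amine trace that keeps adventitious acid from polymerising 7. The benzene ring is closed intermolecularly by the two σ-bonds of the concerted, asynchronous suprafacial [4+2] addition (arene C3–C4 and C5–C6 in product numbering) and becomes a carbocycle once the lactone bridge leaves as CO2. The two bridgehead stereocentres of 8 form without control as a racemate and are erased on extrusion, so the product carries none. The step needs para regiochemistry: the nucleophilic CH2 terminus of 7 must bond to pyrone C6, the δ-carbon of the doubly vinylogous lactone with the largest LUMO coefficient, so that the ketal carbon joins C3, opposite the chain on C5; the preference of the bulky C(OMe)2 end for unhindered C3 over C6 next to the chain points the same way. The saturated ester in the side chain is neither diene nor acceptor and should pass through unchanged.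

**Step 4**
Reactants: 10 3-(4-methoxyphenyl)propyl docosanoate
Product: 11 3-(4-hydroxyphenyl)propyl docosanoate
Conditions: BBr3 (1 M in CH2Cl2, 2.5 equiv), CH2Cl2, −78 → 0 °C; then H2O
Reagents that add atoms: none
Why: Lewis-acid ether cleavage, in which BBr3 complexes the anisole oxygen, bromide removes the methyl group by SN2 attack and water hydrolyses the aryloxyborane; at or below 0 °C this should be much faster than cleavage of the primary alkyl ester.

**Compound list**

1 | docosanoic acid | CCCCCCCCCCCCCCCCCCCCCC(=O)O | starting material
2 | prop-2-en-1-ol (allyl alcohol) | C=CCO | starting material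
3 | prop-2-en-1-yl docosanoate | CCCCCCCCCCCCCCCCCCCCCC(=O)OCC=C | intermediate
4 | 5-bromo-2H-pyran-2-one | O=c1ccc(Br)co1 | starting material
5 | 3-(9-borabicyclo[3.3.1]nonan-9-yl)propyl docosanoate (not isolated) | CCCCCCCCCCCCCCCCCCCCCC(=O)OCCCB1C2CCCC1CCC2 | intermediate
6 | 3-(6-oxo-6H-pyran-3-yl)propyl docosanoate | CCCCCCCCCCCCCCCCCCCCCC(=O)OCCCc1ccc(=O)oc1 | intermediate
7 | 1,1-dimethoxyethene | C=C(OC)OC | starting material
8 | 3-(8,8-dimethoxy-3-oxo-2-oxabicyclo[2.2.2]oct-5-en-6-yl)propyl docosanoate (racemic, not isolated) | CCCCCCCCCCCCCCCCCCCCCC(=O)OCCCC1=CC2C(=O)OC1CC2(OC)OC | intermediate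
9 | 3-(4,4-dimethoxycyclohexa-1,5-dien-1-yl)propyl docosanoate (not isolated) | CCCCCCCCCCCCCCCCCCCCCC(=O)OCCCC1=CCC(OC)(OC)C=C1 | intermediate
10 | 3-(4-methoxyphenyl)propyl docosanoate | CCCCCCCCCCCCCCCCCCCCCC(=O)OCCCc1ccc(OC)cc1 | intermediate
11 | 3-(4-hydroxyphenyl)propyl docosanoate | CCCCCCCCCCCCCCCCCCCCCC(=O)OCCCc1ccc(O)cc1 | target

**Step count**

Total steps: 4. Longest linear sequence: 4 steps (1 → 3 → 6 → 10 → 11).

**Steps most likely to fail**

Step 3. The weakly electron-poor alkylpyrone may add too slowly, so that the ketene acetal is consumed by thermal oligomerisation before cycloaddition, or methanol loss may stall at the diene stage. The fallback gives up the ring construction and sets out from 3. Hydroboration as in step 2 gives borane 5, which is coupled with 1-(benzyloxy)-4-bromobenzene (PdCl2(dppf)·CH2Cl2, K3PO4 aq, THF/DMF, 50 °C) to give 3-[4-(benzyloxy)phenyl]propyl docosanoate F1. Hydrogenolysis (H2, Pd/C, EtOAc/THF, rt) should then free the phenol and rejoin the route at 11.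

Step 2. Ring opening of the pyrone by aqueous base may compete with transmetalation, and the alkylborane may be lost by protodeboronation or β-hydride elimination. The fallback is base-free and sets out from 1. Fischer esterification with 3-bromopropan-1-ol (TsOH·H2O, toluene, Dean–Stark) gives 3-bromopropyl docosanoate F2. Zinc insertion (Zn dust activated with 1,2-dibromoethane and TMSCl, LiCl, THF, 50 °C) gives [3-(docosanoyloxy)propyl]zinc bromide F3. Negishi coupling with 4 (Pd(PPh3)4, THF, rt → 50 °C) comes back to the route at 6.

Step 4. Lewis-acid scission of the alkyl ester may compete with O-demethylation. The fallback sets out from 10. Saponification (LiOH, THF/MeOH/H2O, then dilute HCl) gives 3-(4-methoxyphenyl)propan-1-ol F4 and returns acid 1. Thiolate demethylation (NaSEt, DMF, 130 °C, acidic work-up) gives 3-(4-hydroxyphenyl)propan-1-ol F5. Lipase-catalysed esterification with 1 (immobilised Candida antarctica lipase B, toluene, 60 °C, 4 Å molecular sieves) acylates only the aliphatic hydroxyl and comes back to the route at 11.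

**Further compounds**

F1 | step 3 | 3-[4-(benzyloxy)phenyl]propyl docosanoate | CCCCCCCCCCCCCCCCCCCCCC(=O)OCCCc1ccc(OCc2ccccc2)cc1
F2 | step 2 | 3-bromopropyl docosanoate | CCCCCCCCCCCCCCCCCCCCCC(=O)OCCCBr
F3 | step 2 | [3-(docosanoyloxy)propyl]zinc bromide | CCCCCCCCCCCCCCCCCCCCCC(=O)OCCC[Zn]Br
F4 | step 4 | 3-(4-methoxyphenyl)propan-1-ol | COc1ccc(CCCO)cc1
F5 | step 4 | 3-(4-hydroxyphenyl)propan-1-ol | OCCCc1ccc(O)cc1
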